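The easy step is to count equivalents. If Jc and Jd trapped the intermediate Jb with equal rate constants, Jb would at the start split as the charges do, so I take as the zero of the scale the charge odds ρ = 0.700, the equivalents of Jc over those of Jd.

| setting | summer | dawn | spring | autumn | epsilon | alpha | beta | delta |
|---|---|---|---|---|---|---|---|---|
| Ja | 0.10 M | 0.050 M | 0.20 M | 0.10 M | 0.10 M | 0.10 M (fed, over 2.00 min) | 0.10 M | 0.10 M |
| Jc | 1.05 equiv | 1.05 equiv | 1.05 equiv | 1.05 equiv | 1.05 equiv | 1.05 equiv | 1.05 equiv (fed, over 2.00 min) | 1.05 equiv |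
| Jd | 1.5 equiv | 1.5 equiv | 1.5 equiv | 3 equiv | 1.50 equiv | 1.50 equiv | 1.50 equiv | 1.50 equiv |
| remark | run made earlier | run made earlier | run made earlier | run made earlier | a closed flask charged with all of it at once and left for 2.0 min | a stirred flask in which Ja is dosed at a steady rate over 2.00 min without added volume, worked up at 2.0 min | a stirred flask in which Jc is dosed at a steady rate over 2.00 min without added volume, worked up at 2.0 min | a single well-mixed tank run continuously and read at steady state, 2.0 min in it on average |
| time |  |  |  |  | 2.0 min | 2.0 min | 2.0 min |  |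

| run | time / s | Jf / % | Ja / % |
|---|---|---|---|
| summer | 10.0 | 5 | 80 |
| summer | 12.0 | 3 | 84 |
| summer | 20.0 | 6 | 68 |
| summer | 30.0 | 9 | 52 |
| summer | 50.0 | 11 | 32 |
| summer | 80.0 | 11 | 22 |
| dawn | 10.0 | 6 | 84 |
| dawn | 20.0 | 8 | 63 |
| dawn | 30.0 | 11 | 53 |
| dawn | 50.0 | 19 | 35 |
| dawn | 80.0 | 20 | 19 |
| dawn | 90.0 | 22 | 14 |
| dawn | 120 | 21 | 8 |
| spring | 15.0 | 4 | 74 |
| spring | 30.0 | 8 | 54 |
| spring | 50.0 | 6 | 33 |
| spring | 60.0 | 6 | 31 |
| spring | 80.0 | 9 | 19 |
| spring | 90.0 | 10 | 16 |
| spring | 120 | 7 | 9 |
| autumn | 10.0 | 6 | 85 |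
| autumn | 20.0 | 1 | 63 |
| autumn | 30.0 | 3 | 55 |
| autumn | 60.0 | 4 | 26 |
| autumn | 120 | 1 | 9 |

(each reading ± 2 percentage points)

- the stated concentrations are those of everything mixed, before any reaction; amounts are the same in each set-up
- candidate steps: Ja <-> Jb; Jc + Jb -> Jf; Jd + Jb -> Jg; Jd + Jf -> Jh; Jd -> Je
- the feed brings no volume worth counting
- the earlier runs were made in a closed, stirred flask

- the set-up with the highest amount of Jf at the outlet or at the end, in percent of the Ja put in ("none" if the first two lie within 2 percentage points) (epsilon / alpha / beta / delta / none)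
- amount of Jf at the outlet or at the end, in percent of the Ja put in, epsilon
- amount of Jf at the outlet or at the end, in percent of the Ja put in, alpha
- amount of Jf at the outlet or at the end, in percent of the Ja put in, beta
- amount of Jf at the outlet or at the end, in percent of the Ja put in, delta

Does Ja set the pace? At 30.0 s the Ja reading is 53% at 0.050 M and 54% at 0.20 M, so the loss of Ja looks first-order, with Ja to Jb as the rate-limiting step. The summer readings give a half-life of about 36.9 s.

Does Jf survive? At 30.0 s Jf reads 9% with 1.5 equiv of Jd and 3% with 3 equiv, so I suspect the candidate step Jd + Jf → Jh. To compare a flask with ρ, I therefore count Jf plus Jh against Jg; these route odds are what I hold against ρ.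

Does the way of charging matter? Dosing lasts 2.00 min, longer than that half-life. So in beta Jb forms while Jc lags, which I expect to put the route odds below ρ, and in alpha I expect Jf to be made late, with less time beside Jd. I commit to alpha on top and beta below epsilon.

The forecast differs: 9% for epsilon, 8.5% for alpha, 5% for beta, 8.5% for delta, hence "none". Of beta it says “early Jb is starved of Jc and goes to Jg”.

    Ja ⇌ Jb (K = 0.300, k = 0.0210 /s)
    Jc + Jb → Jf (k = 180 /M/s)
    Jd + Jb → Jg (k = 170 /M/s)
    Jd + Jf → Jh (k = 0.880 /M/s)
    Jd → Je (k = 0.0110 /s)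

The flask gives 18.9% of Jf in alpha, above 14.5% in epsilon, 12.7% in beta and 9.00% in delta, so the best is alpha. Alpha at 2.00 min still holds 36.6% of the Ja charged. Its route odds are 1.94, which is 2.78 times ρ; this gain is an apparent selectivity factor.

In the neighbour of alpha with 0.420 equiv of Jc, ρ falls to 0.280, and the same gain gives route odds of 0.778. That flask shows 0.749, with 13.5% of Jf.

The readings are simulated with constants of no real substance, noise included.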